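**Plan**
1. Retrosynthesis: the acetate C–O bond is cut first, then C11–C12 (a C11 phenyl sulfone on the decalin and a C12–C23 allylic bromide from farnesol), then C9–C11 and C8–O back to a C9 ketone, and last C4–C5 and C1–C10 of ring A.
2. Enabling feature: ring A carries the C3 carbonyl next to the gem-dimethyl carbon C4, H-5 cis to CH3-10, and a quaternary C10. C1–C4 therefore map onto a 2-silyloxy-1,1-dimethyl diene and C5=C10 onto the alkene of 2-methylcyclohex-2-enone, whose carbonyl becomes C9.
3. Forward: ring B is bought as the enone and ring A is closed on it by the Diels–Alder step. C9 is then changed from ketone to the carbon bearing C11, C8 is oxygenated, and the C12–C23 chain is joined last by sulfone alkylation.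
4. Stereochemistry: cis H-5/CH3-10 from suprafacial cycloaddition, their absolute sense from a chiral Lewis acid; C8 from a tartrate-controlled epoxidation; C9 from a hydroxyl-directed hydrogenation; the three E alkenes from (2E,6E)-farnesol and an E-selective SeO2 oxidation.

Key step: step 2

Remark: the SMILES is read literally as (5S,8R,9R,10S), i.e. H-5 and CH3-10 on the same face (called β), 8-OH α, 8-CH3 β, H-9 α and the C9 side chain β. Ring carbons are C1–C10 (C3 carbonyl, C4 gem-dimethyl, C5/C10 ring fusion); chain carbons are C11–C23 counted outward from C9 (C23 = CH2OAc).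

Remark: the C2=C3 triisopropylsilyl enol ether formed in step 2 is kept as the mask of the C3 ketone until step 19, so no peracid, halogen or ozone is used on the ring fragment.

**Step 1**
Reactants: 1 4-methylpent-1-en-3-one
Product: 2 4-methyl-3-(triisopropylsilyloxy)penta-1,3-diene
Conditions: i-Pr3SiOTf, Et3N, CH2Cl2, 0 °C
Reagents that add atoms: triisopropylsilyl trifluoromethanesulfonate, CC(C)[Si](C(C)C)(C(C)C)OS(=O)(=O)C(F)(F)F
Why: Soft enolisation with silyl triflate and amine (silyl enol ether formation) can only remove the isopropyl methine hydrogen, so the 2-silyloxydiene forms as a single regioisomer.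

**Step 2**
Reactants: 2 4-methyl-3-(triisopropylsilyloxy)penta-1,3-diene; 3 2-methylcyclohex-2-en-1-one
Product: 4 cis-fused adduct (4aR,8aS)-5,5,8a-trimethyl-6-(triisopropylsilyloxy)-3,4,4a,5,8,8a-hexahydronaphthalen-1(2H)-one (C9 ketone; C2=C3 silyl enol ether; H-5 and CH3-10 β)
Conditions: tetrahydro-1-(2-methylphenyl)-3,3-diphenyl-1H,3H-pyrrolo[1,2-c][1,3,2]oxazaborole (cat.; antipode chosen for the 10S configuration of 4) activated by AlBr3 (cat.), CH2Cl2, −78 → −40 °C; Et3N quench
Reagents that add atoms: none
Why: Proposed new method: the AlBr3-activated oxazaborolidine binds the enone carbonyl, so the nucleophilic enol-ether carbon C4 of 2 bonds first to the β-carbon C5 and the vinyl terminus C1 then bonds to the α-carbon C10, a strongly asynchronous [4+2] addition that in the limit is a Mukaiyama–Michael step followed by 6-endo-trig collapse of the metal enolate onto the silyloxyallyl cation; the closest known reactions are the Diels–Alder addition of hindered 2-silyloxydienes to 2-methylcycloalkenones under achiral mixed AlBr3/AlMe3 activation and oxazaborolidinium-catalysed cycloadditions of 2-silyloxydienes to unsubstituted cycloalkenones. Ring A is closed by this [4+2] cycloaddition, suprafacial on the ring alkene, which forces H-5 and CH3-10 to be cis. The absolute configuration (attack on the C2-Si/C3-Si face of 3, giving 10S) must come from the catalyst shielding one face of the bound enone; because the α-methyl group removes the α-C–H contact that normally organises such complexes, the catalyst antipode and its B-aryl group will have to be screened. Regioselectivity is secured by the polarity match between the enol-ether terminus and the enone β-carbon. The Z-methyl group at the diene terminus disfavours a synchronous s-cis transition state, which is why strong Lewis-acid activation is needed, and the triisopropylsilyl group is chosen so that the product enol ether survives it.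

**Step 3**
Reactants: 4 cis-fused adduct
Product: 6 8-methyl-9-ketone (both C8 epimers), via lithium enolate 5 (not isolated)
Conditions: LiN(i-Pr)2, THF, −78 °C; then MeI, −78 → 0 °C
Reagents that add atoms: iodomethane, CI
Why: C9 is flanked by quaternary C10, so only the C8 enolate can form and it is C-methylated (enolate alkylation); the new C8 stereocentre is a mixture of epimers and is erased in step 4.

**Step 4**
Reactants: 6 8-methyl-9-ketone
Product: 8 C9 enol triflate (C8=C9; CH3 on C8), via potassium enolate 7 (not isolated)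
Conditions: KN(SiMe3)2, THF, −78 → 0 °C; then PhNTf2, 0 °C → rt
Reagents that add atoms: N-phenylbis(trifluoromethanesulfonimide), O=S(=O)(N(c1ccccc1)S(=O)(=O)C(F)(F)F)C(F)(F)F
Why: The only possible enolate (C8=C9) is trapped on oxygen to give the tetrasubstituted enol triflate (enol triflate formation).

**Step 5**
Reactants: 8 C9 enol triflate
Product: 9 methyl ester (CO2CH3 = C11 on C9; C8=C9)
Conditions: Pd(OAc)2 (cat.), Ph2P(CH2)3PPh2 (cat.), CO (1 atm), MeOH, Et3N, DMF, 70 °C
Reagents that add atoms: carbon monoxide, [C-]#[O+]; methanol, CO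
Why: Oxidative addition of the enol triflate to zerovalent palladium, CO insertion and methanolysis give the enoate, as with β-cyclogeranate-type triflates (palladium-catalysed alkoxycarbonylation).

**Step 6**
Reactants: 9 methyl ester
Product: 10 allylic alcohol (C11H2OH on C9; C8=C9)
Conditions: i-Bu2AlH, CH2Cl2, −78 → 0 °C
Reagents that add atoms: none
Why: The aluminium hydride reduces the hindered enoate to the primary allylic alcohol and leaves the silyl enol ether alone (1,2-reduction of an ester).

**Step 7**
Reactants: 10 allylic alcohol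
Product: 11 8α,9α-epoxy-11-ol
Conditions: Ti(Oi-Pr)4 (cat.), D-(−)-diethyl tartrate (cat.), t-BuOOH, 4 Å molecular sieves, CH2Cl2, −20 °C
Reagents that add atoms: tert-butyl hydroperoxide, CC(C)(C)OO
Why: Katsuki–Sharpless asymmetric epoxidation transfers oxygen only to the alkene of the titanium-bound allylic alcohol (the C2=C3 enol ether is no ligand and stays), and with the D-(−)-tartrate it should enter from the α face, setting C8 (O α, CH3 β) and C9 under reagent control, while any minor enantiomer carried from step 2 becomes a separable diastereomer.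

**Step 8**
Reactants: 11 8α,9α-epoxy-11-ol
Product: 12 8α,9α-epoxy-11-(phenylthio) compound
Conditions: PhSSPh, n-Bu3P, pyridine, rt
Reagents that add atoms: diphenyl disulfide, c1ccc(cc1)SSc1ccccc1
Why: In this Hata-type redox condensation the alkoxyphosphonium ion is displaced by thiophenolate at primary C11 (SN2), while both epoxide carbons are fully substituted and inert to thiolate.

**Step 9**
Reactants: 12 epoxy sulfide
Product: 13 8α,9α-epoxy-11-(phenylsulfonyl) compound
Conditions: Pr4N[RuO4] (cat.), N-methylmorpholine N-oxide, 4 Å molecular sieves, MeCN, rt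
Reagents that add atoms: N-methylmorpholine N-oxide, C[N+]1([O-])CCOCC1
Why: Perruthenate-catalysed oxidation takes the sulfide to the sulfone without epoxidising electron-rich alkenes, so the silyl enol ether, which a peracid would destroy, is kept (catalytic sulfide oxidation).

**Step 10**
Reactants: 13 epoxy sulfone
Product: 14 γ-hydroxy vinyl sulfone (8α-OH, 8β-CH3, C9=C11H–SO2Ph, E/Z mixture)
Conditions: KOt-Bu (cat.), t-BuOH–THF, 0 °C → rt
Reagents that add atoms: none
Why: Deprotonation α to the sulfone and E1cB opening of the C9–O bond give the γ-hydroxy vinyl sulfone (base-induced epoxy sulfone isomerisation); the C8–O bond is untouched, so C8 keeps its configuration, and with C8 and C10 quaternary the alkene cannot migrate further.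

**Step 11**
Reactants: 14 γ-hydroxy vinyl sulfone
Product: 15 hydroxy sulfone (8α-OH, H-9 α, C11H2SO2Ph β)
Conditions: H2 (1 atm), [Ir(cod)(PCy3)(py)]PF6 (cat.), CH2Cl2, rt
Reagents that add atoms: none
Why: In this hydroxyl-directed homogeneous hydrogenation the cationic iridium centre binds the tertiary 8α-OH and the adjacent alkene and adds H2 from that α face, so H-9 ends up cis to the hydroxyl and C11 β from either alkene isomer, while the undirected and hindered C2=C3 enol ether should react far more slowly.

**Step 12**
Reactants: 16 (2E,6E)-farnesol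
Product: 17 (2E,6E)-farnesyl acetate
Conditions: Ac2O, pyridine, CH2Cl2, rt
Reagents that add atoms: acetic anhydride, CC(=O)OC(C)=O
Why: Esterification masks the allylic alcohol for the selenium oxidation.

**Step 13**
Reactants: 17 (2E,6E)-farnesyl acetate
Product: 18 (2E,6E,10E)-12-hydroxy-3,7,11-trimethyldodeca-2,6,10-trien-1-yl acetate
Conditions: SeO2 (cat.), t-BuOOH, salicylic acid (cat.), CH2Cl2, rt
Reagents that add atoms: tert-butyl hydroperoxide, CC(C)(C)OO; selenium dioxide (oxygen carrier), O=[Se]=O
Why: SeO2 allylic oxidation (ene reaction, then [2,3]-sigmatropic shift) attacks the terminal trisubstituted alkene at its E-methyl group and gives the (10E)-allylic alcohol that becomes C21=C22–C23.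

**Step 14**
Reactants: 18 hydroxy acetate
Product: 19 (2E,6E,10E)-12-(tert-butyldimethylsilyloxy)-3,7,11-trimethyldodeca-2,6,10-trien-1-yl acetate
Conditions: t-BuMe2SiCl, imidazole, DMF, rt
Reagents that add atoms: tert-butyldimethylsilyl chloride, CC(C)(C)[Si](C)(C)Cl
Why: Silylation protects the new primary alcohol with a group that withstands organolithium and amalgam conditions and falls with fluoride in step 19.

**Step 15**
Reactants: 19 silyl ether acetate
Product: 20 (2E,6E,10E)-12-(tert-butyldimethylsilyloxy)-3,7,11-trimethyldodeca-2,6,10-trien-1-ol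
Conditions: K2CO3 (cat.), MeOH, rt
Reagents that add atoms: none
Why: Base-catalysed transesterification removes the acetate and leaves the silyl ether.

**Step 16**
Reactants: 20 silyl ether alcohol
Product: 21 (2E,6E,10E)-1-bromo-12-(tert-butyldimethylsilyloxy)-3,7,11-trimethyldodeca-2,6,10-triene
Conditions: CBr4, PPh3, CH2Cl2, 0 °C
Reagents that add atoms: tetrabromomethane, BrC(Br)(Br)Br
Why: The Appel reaction converts the primary allylic alcohol to the bromide under neutral conditions without allylic transposition or loss of alkene geometry.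

**Step 17**
Reactants: 15 hydroxy sulfone; 21 allylic bromide
Product: 23 coupled sulfone (C11 epimers; C3 silyl enol ether; 23-O-silyl ether), via dilithio sulfone 22 (not isolated)
Conditions: n-BuLi (2 equiv), THF–HMPA, −78 °C; then 21, −78 → −20 °C; H2O
Reagents that add atoms: none
Why: The alkoxide/α-sulfonyl carbanion is alkylated on carbon by the allylic bromide (SN2 sulfone alkylation), forming C11–C12 with the E alkenes untouched; the new C11 stereocentre is a mixture and is erased in step 18.

**Step 18**
Reactants: 23 coupled sulfone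
Product: 24 desulfonylated bis-silyl compound (8α-OH; C3 silyl enol ether; 23-O-silyl ether)
Conditions: Na(Hg), Na2HPO4, MeOH–THF, −20 °C
Reagents that add atoms: none
Why: Electron transfer cleaves the C–S bond of the alkyl phenyl sulfone (reductive desulfonylation); the sulfone is homoallylic, so no alkene can shift, and the γ-hydroxyl cannot be eliminated.

**Step 19**
Reactants: 24 bis-silyl compound
Product: 25 8α,23-dihydroxy-3-ketone (the deacetyl target)
Conditions: Bu4NF, THF, 0 °C → rt
Reagents that add atoms: none
Why: Fluoride desilylation cleaves the enol ether to the C3 ketone (protonation at C2; C4 is quaternary, so no stereocentre is at risk) and frees the primary alcohol.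

**Step 20**
Reactants: 25 dihydroxy ketone
Product: 26 target as defined by the given SMILES
Conditions: Ac2O, pyridine, CH2Cl2, 0 °C
Reagents that add atoms: acetic anhydride, CC(=O)OC(C)=O
Why: Acetylation under mild base takes the primary allylic alcohol and leaves the hindered tertiary C8 hydroxyl free (selective esterification).

**Compound list**
1 | 4-methylpent-1-en-3-one | C=CC(=O)C(C)C | starting material
2 | 4-methyl-3-(triisopropylsilyloxy)penta-1,3-diene | C=CC(O[Si](C(C)C)(C(C)C)C(C)C)=C(C)C | intermediate
3 | 2-methylcyclohex-2-en-1-one | CC1=CCCCC1=O | starting material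
4 | (4aR,8aS)-5,5,8a-trimethyl-6-(triisopropylsilyloxy)-3,4,4a,5,8,8a-hexahydronaphthalen-1(2H)-one (cis-fused; C9 ketone; C2=C3 silyl enol ether) | O=C1[C@@]2(C)CC=C(O[Si](C(C)C)(C(C)C)C(C)C)C(C)(C)[C@H]2CCC1 | intermediate
5 | lithium C8=C9 enolate of 4 (not isolated) | [Li]OC1[C@@]2(C)CC=C(O[Si](C(C)C)(C(C)C)C(C)C)C(C)(C)[C@H]2CCC=1 | intermediate
6 | 8-methyl derivative of 4 (8-methyl-9-ketone, C8 epimers) | O=C1[C@@]2(C)CC=C(O[Si](C(C)C)(C(C)C)C(C)C)C(C)(C)[C@H]2CCC1C | intermediate
7 | potassium C8=C9 enolate of 6 (not isolated) | [K]OC1[C@@]2(C)CC=C(O[Si](C(C)C)(C(C)C)C(C)C)C(C)(C)[C@H]2CCC=1C | intermediate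
8 | C9 enol triflate (C8=C9, CH3 on C8) | O=S(=O)(OC1[C@@]2(C)CC=C(O[Si](C(C)C)(C(C)C)C(C)C)C(C)(C)[C@H]2CCC=1C)C(F)(F)F | intermediate
9 | methyl ester (C11 = CO2CH3 on C9, C8=C9) | COC(=O)C1[C@@]2(C)CC=C(O[Si](C(C)C)(C(C)C)C(C)C)C(C)(C)[C@H]2CCC=1C | intermediate
10 | allylic alcohol (C11H2OH on C9, C8=C9) | OCC1[C@@]2(C)CC=C(O[Si](C(C)C)(C(C)C)C(C)C)C(C)(C)[C@H]2CCC=1C | intermediate
11 | 8α,9α-epoxy-11-ol (8-CH3 β) | OC[C@]1(O3)[C@@]2(C)CC=C(O[Si](C(C)C)(C(C)C)C(C)C)C(C)(C)[C@H]2CC[C@]13C | intermediate
12 | 8α,9α-epoxy-11-(phenylthio) compound | c4ccccc4SC[C@]1(O3)[C@@]2(C)CC=C(O[Si](C(C)C)(C(C)C)C(C)C)C(C)(C)[C@H]2CC[C@]13C | intermediate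
13 | 8α,9α-epoxy-11-(phenylsulfonyl) compound | O=S(=O)(c4ccccc4)C[C@]1(O3)[C@@]2(C)CC=C(O[Si](C(C)C)(C(C)C)C(C)C)C(C)(C)[C@H]2CC[C@]13C | intermediate
14 | γ-hydroxy vinyl sulfone (8α-OH, 8β-CH3, C9=C11H–SO2Ph, E/Z mixture) | O=S(=O)(c4ccccc4)C=C1[C@@]2(C)CC=C(O[Si](C(C)C)(C(C)C)C(C)C)C(C)(C)[C@H]2CC[C@@]1(C)O | intermediate
15 | hydroxy sulfone (8α-OH, H-9 α, C11H2SO2Ph β) | O=S(=O)(c4ccccc4)C[C@@H]1[C@@]2(C)CC=C(O[Si](C(C)C)(C(C)C)C(C)C)C(C)(C)[C@H]2CC[C@@]1(C)O | intermediate
16 | (2E,6E)-farnesol | CC(C)=CCC/C(C)=C/CC/C(C)=C/CO | starting material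
17 | (2E,6E)-farnesyl acetate | CC(C)=CCC/C(C)=C/CC/C(C)=C/COC(C)=O | intermediate
18 | (2E,6E,10E)-12-hydroxy-3,7,11-trimethyldodeca-2,6,10-trien-1-yl acetate | OC/C(C)=C/CC/C(C)=C/CC/C(C)=C/COC(C)=O | intermediate
19 | (2E,6E,10E)-12-(tert-butyldimethylsilyloxy)-3,7,11-trimethyldodeca-2,6,10-trien-1-yl acetate | CC(C)(C)[Si](C)(C)OC/C(C)=C/CC/C(C)=C/CC/C(C)=C/COC(C)=O | intermediate
20 | (2E,6E,10E)-12-(tert-butyldimethylsilyloxy)-3,7,11-trimethyldodeca-2,6,10-trien-1-ol | CC(C)(C)[Si](C)(C)OC/C(C)=C/CC/C(C)=C/CC/C(C)=C/CO | intermediate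
21 | (2E,6E,10E)-1-bromo-12-(tert-butyldimethylsilyloxy)-3,7,11-trimethyldodeca-2,6,10-triene | CC(C)(C)[Si](C)(C)OC/C(C)=C/CC/C(C)=C/CC/C(C)=C/CBr | intermediate
22 | C8-O,C11-dilithio derivative of 15 (not isolated) | [Li]C(S(=O)(=O)c4ccccc4)[C@@H]1[C@@]2(C)CC=C(O[Si](C(C)C)(C(C)C)C(C)C)C(C)(C)[C@H]2CC[C@@]1(C)O[Li] | intermediate
23 | coupled sulfone (11-phenylsulfonyl, C11 epimers; full C11–C23 chain; 23-O-silyl ether; C3 silyl enol ether) | CC(C)(C)[Si](C)(C)OC/C(C)=C/CC/C(C)=C/CC/C(C)=C/CC(S(=O)(=O)c4ccccc4)[C@@H]1[C@@]2(C)CC=C(O[Si](C(C)C)(C(C)C)C(C)C)C(C)(C)[C@H]2CC[C@@]1(C)O | intermediate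
24 | desulfonylated bis-silyl compound (8α-OH; C3 silyl enol ether; 23-O-silyl ether) | CC(C)(C)[Si](C)(C)OC/C(C)=C/CC/C(C)=C/CC/C(C)=C/CC[C@@H]1[C@@]2(C)CC=C(O[Si](C(C)C)(C(C)C)C(C)C)C(C)(C)[C@H]2CC[C@@]1(C)O | intermediate
25 | 8α,23-dihydroxy-3-ketone (deacetyl target) | OC/C(C)=C/CC/C(C)=C/CC/C(C)=C/CC[C@@H]1[C@@]2(C)CCC(=O)C(C)(C)[C@H]2CC[C@@]1(C)O | intermediate
26 | target, (5S,8R,9R,10S) as in the given SMILES | CC(=O)OC/C(C)=C/CC/C(C)=C/CC/C(C)=C/CC[C@@H]1[C@@]2(C)CCC(=O)C(C)(C)[C@H]2CC[C@@]1(C)O | target

**Summary**
Total step count: 20. Longest linear sequence: 15 steps (steps 1–11 and 17–20); the side chain takes 5 steps (12–16).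

**Steps most likely to fail**

1. Step 2 (proposed new method). The risk is low conversion of two doubly hindered partners, or poor enantiofacial discrimination because the α-methyl enone cannot make the usual α-C–H contact with the catalyst. The fallback uses known chemistry and sets out from 2 and 3. The cycloaddition is run with the achiral mixed Lewis acid AlBr3/AlMe3 in toluene–CH2Cl2 at low temperature, the documented conditions for this class of hindered partners, which should give the racemic cis adduct F1. This is resolved by preparative chromatography on a chiral stationary phase (cellulose tris(3,5-dimethylphenylcarbamate), hexane/i-PrOH). The unwanted enantiomer F2 is set aside and the route is rejoined at 4. The tartrate-controlled epoxidation of step 7 then serves as a second check on enantiopurity.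

2. Step 7. The risk is slow or face-unselective oxygen transfer if the folded cis-decalin opposes the tartrate at this tetrasubstituted alkene (mismatched pairing).

3. Step 11. The risk is sluggish hydrogenation of a trisubstituted vinyl sulfone wedged between two quaternary carbons, with competing reduction of the silyl enol ether if the reaction is forced. The fallback sets out from 14 and replaces H2 by alkoxide-directed hydride delivery. LiAlH4 (or NaAlH2(OCH2CH2OMe)2) in THF at low temperature forms the C8 alkoxyaluminate, which passes hydride to C9 through a five-membered transition state, conjugate to the sulfone and again on the α face. Aqueous work-up protonates C11 and the route is rejoined at 15. No new compound is made.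

**Further compounds**
F1 | step 2 | racemic cis adduct (4 together with its enantiomer) | O=C1[C@@]2(C)CC=C(O[Si](C(C)C)(C(C)C)C(C)C)C(C)(C)[C@H]2CCC1.O=C1[C@]2(C)CC=C(O[Si](C(C)C)(C(C)C)C(C)C)C(C)(C)[C@@H]2CCC1
F2 | step 2 | enantiomer of 4, (4aS,8aR) | O=C1[C@]2(C)CC=C(O[Si](C(C)C)(C(C)C)C(C)C)C(C)(C)[C@@H]2CCC1
F0 | step 11 | none | none
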